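The product in elm stops climbing: its last three readings average 0.328 of the substrate charged, and maple's last reading is 33.5%, although maple had less precatalyst and a colder bath.

in all of them: substrate 19 mM; reagent 22.8 mM
- elm: precatalyst 0.47 mM; temperature 5 °C; the very flask that is asked about, followed so far
- maple: precatalyst 0.31 mM; temperature 0 °C; run made earlier
- flask: precatalyst 0.47 mM; temperature 5 °C; time 2.0 min

| run | time / s | product / % | substrate / % |
|---|---|---|---|
| elm | 10.0 | 30.0 | 69.3 |
| elm | 20.0 | 30.2 | 67.0 |
| elm | 30.0 | 32.2 | 67.2 |
| elm | 50.0 | 33.8 | 68.2 |
| elm | 80.0 | 32.4 | 67.5 |
| maple | 10.0 | 21.7 | 79.1 |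
| maple | 20.0 | 27.9 | 69.5 |
| maple | 30.0 | 30.2 | 67.0 |
| maple | 40.0 | 31.6 | 65.4 |
| maple | 50.0 | 33.5 | 66.3 |

(each reading ± 1 percentage point)

- additions leave the volume as it is
- a reading or a percentage of product counts all its forms, free or not

- north-west: at 2.0 min add precatalyst, 100% of the amount charged, then wait 40 s
- south-east: at 2.0 min add reagent, 50.0% of the amount charged, then wait 40 s
- west: change nothing and wait 40 s more
- north-east: at 2.0 min raise the temperature by 25 K, then wait 40 s

1. product, in percent of the substrate first charged, at 2.0 min
2. the remedy with the largest gain of product, or "none" below 2 percentage points (north-west / south-east / west / north-east / none)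
3. product present, in percent of the substrate first charged, after south-east
4. product present, in percent of the substrate first charged, after west

I turn the question round and ask what the readings would have to show for waiting to pay. Elm would have to be rising, yet from 30.0 s to 80.0 s its product moves 0.2 percentage points, less than the scatter of 1 point. So I read the stop as a balance, thermodynamic control rather than kinetic, and measure it in fractions of the substrate charge: p product, a substrate, b free reagent. With 1.20 equivalents charged, the balance number Q is

Q = p/(a·b) = 0.328 / (0.672 × 0.872) = 0.560

Q·b is the ratio of product to substrate, so the even case, product equal to substrate, is a ratio of one. Elm's readings stand at Q·b = 0.488, about half of the even case.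

Catalyst and time do not enter Q, so I expect north-west and west to stay at 0.328. For south-east to be useless, b would have to stay put, but the addition lifts the charge to 1.80 equivalents. Solving p = Q·a·b, with a and b shrinking as p grows, I commit to 43.3%.

The forecast says 33% now, 33% after west, and south-east as the remedy with 42.5%, on the ground that “Extra reagent shifts the equilibrium.” My figure lies 0.80 points above its value.

The flask gives 32.5% now and 32.5% after west, and south-east reaches 50.0%, 6.7 points above my figure.

    precatalyst → catalyst (k = 0.0520 /s, Ea = 76.0 kJ/mol)
    catalyst ⇌ dormant form (K = 26.0, k = 2.30 /s, Ea = 70.0 kJ/mol, ΔH = −45.0 kJ/mol)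
    substrate + reagent + catalyst ⇌ product + catalyst, rate k3*[substrate]*[reagent]*[catalyst] forward; the back reaction follows from the equilibrium constant (K = 29.0 /M, k = 3.00 × 10⁵ /M²/s, Ea = 15.0 kJ/mol, ΔH = 1.00 kJ/mol)
    crystals ⇌ product, rate k4*(cs4 - [product]) while solid is left; crystals form when [product] > cs4 (solubility = 6.80 mM, k = 9.20 /s)
    (constants at 5 °C)

Crystals appear once dissolved product passes 0.358 of the charge, and at 2.00 min the flask holds 0% of them. After south-east, b = 1.30 and a = 0.500, so Q·a·b = 0.364, my estimate from the readings for the dissolved product, which stands above that limit of 0.358. With dissolved product at the limit, 0.142 of the charge is crystals.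

A neighbour flask has 57 mM of reagent, or 3.00 equivalents. Setting Q·a·b equal to 0.358 gives 72.0% product, counting crystals. Computed, it holds 71.6%, with 35.8% as crystals.

The numbers in the tables stem from a simulated flask on assumed constants, and the scatter is random.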